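**Retrosynthetic overview**

1. Feature: the pyranone C3=C4 bond (ring B) joins C4, a former aldehyde carbon on ring A, to C3, the α-carbon of an arylacetic ester whose carbonyl is C2. Ring C (C3' ketone, C4' carbinol with the prenyl group, C5' CH2, C6' ketone) is a dearomatized 5-hydroxy-2-methoxy-4-prenylphenyl ring.
2. Last disconnection: the C6' ketone comes from a methyl enol ether, and the C4' hydroxyl from enantioselective ortho-hydroxylative dearomatization of the ring C phenol with a chiral pentavalent iodine reagent.
3. Key disconnection: C3=C4 by intramolecular Knoevenagel condensation of a 2-formyl-5-methoxyphenyl arylacetate, which closes ring B.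
4. Ester C–O bond back to 2-hydroxy-4-methoxybenzaldehyde and the arylacetic acid. The acid comes from homogentisic acid lactone by bromination, silylation, methanolysis/O-methylation, Stille prenylation and saponification.
5. Ring order: rings A and C are bought as benzene rings, ring B is closed in step 7, ring C is dearomatized in steps 9 and 10.

Key step: step 7

Assumption: which antipode of the axially chiral reagent of step 9 gives the (R)-carbinol has to be fixed by a trial on the phenol; the (R)-reagent is written, and the (S)-reagent is used instead if the trial calls for it.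

**Route**

Step 1
Reactants: 1 homogentisic acid lactone (5-hydroxybenzofuran-2(3H)-one)
Product: 2 6-bromo-5-hydroxybenzofuran-2(3H)-one
Conditions: N-bromosuccinimide (1.0 equiv), MeCN, −10 to 0 °C, dark
Reagents that add atoms: N-bromosuccinimide, O=C1CCC(=O)N1Br
Why: Electrophilic aromatic bromination of the free phenol, whose para position is blocked by the ring oxygen; of the two ortho carbons, C6 (para to the ring CH2) is the less hindered, as in 4-substitution of 2,5-dioxygenated phenylalkyl compounds, so the halogen should enter where the prenyl group belongs.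

Step 2
Reactants: 2 6-bromo-5-hydroxybenzofuran-2(3H)-one
Product: 3 6-bromo-5-(triisopropylsilyloxy)benzofuran-2(3H)-one
Conditions: chlorotriisopropylsilane (1.2 equiv), imidazole (2.0 equiv), DMF, 0 °C to rt
Reagents that add atoms: chlorotriisopropylsilane, CC(C)[Si](Cl)(C(C)C)C(C)C
Why: Silylation of the phenol with a silyl chloride and imidazole leaves the enolizable aryl lactone alone, and the bulky triisopropylsilyl ether is chosen because it must later outlast carbonate, cold hydroxide and an amidine base.

Step 3
Reactants: 3 6-bromo-5-(triisopropylsilyloxy)benzofuran-2(3H)-one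
Product: 5 methyl 2-[4-bromo-2-methoxy-5-(triisopropylsilyloxy)phenyl]acetate, via hydroxy ester 4 (not isolated)
Conditions: 10-camphorsulfonic acid (10 mol %), MeOH, rt; solid NaHCO3, concentrate below 30 °C; then MeI (3 equiv), K2CO3 (2 equiv), acetone, rt to 40 °C
Reagents that add atoms: methanol, CO; iodomethane, CI
Why: Acid-catalysed methanolysis (transesterification) of the reactive aryl lactone frees only the former lactone oxygen as a phenol while the aryl silyl ether is acid-stable, and Williamson methylation of that phenoxide fixes the methyl/silyl differentiation of the two hydroquinone oxygens.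

Step 4
Reactants: 5 methyl 2-[4-bromo-2-methoxy-5-(triisopropylsilyloxy)phenyl]acetate; 6 tributyl(3-methylbut-2-en-1-yl)stannane (commercial)
Product: 7 methyl 2-[2-methoxy-4-(3-methylbut-2-en-1-yl)-5-(triisopropylsilyloxy)phenyl]acetate
Conditions: Pd(PPh3)4 (5 mol %), degassed DMF, 95 °C
Reagents that add atoms: none
Why: Stille coupling, in which oxidative addition of the aryl bromide to zerovalent palladium, transfer of the prenyl group from tin and reductive elimination give the linear 3,3-dimethylallyl arene under neutral conditions that spare the ester and the silyl ether.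

Step 5
Reactants: 7 methyl 2-[2-methoxy-4-(3-methylbut-2-en-1-yl)-5-(triisopropylsilyloxy)phenyl]acetate
Product: 8 2-[2-methoxy-4-(3-methylbut-2-en-1-yl)-5-(triisopropylsilyloxy)phenyl]acetic acid
Conditions: LiOH·H2O (2.0 equiv), THF/H2O 3:1, 0 °C to rt; then 1 M HCl to pH 3 at 0 °C
Reagents that add atoms: lithium hydroxide, [Li+].[OH-]
Why: Saponification of the unhindered methyl arylacetate is fast at 0 °C, whereas the triisopropylsilyl ether, flanked by the prenyl CH2, should be attacked only slowly by cold hydroxide.

Step 6
Reactants: 8 2-[2-methoxy-4-(3-methylbut-2-en-1-yl)-5-(triisopropylsilyloxy)phenyl]acetic acid; 9 2-hydroxy-4-methoxybenzaldehyde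
Product: 10 2-formyl-5-methoxyphenyl 2-[2-methoxy-4-(3-methylbut-2-en-1-yl)-5-(triisopropylsilyloxy)phenyl]acetate
Conditions: N,N'-dicyclohexylcarbodiimide (1.1 equiv), 4-(dimethylamino)pyridine (10 mol %), CH2Cl2, 0 °C to rt
Reagents that add atoms: none
Why: Steglich esterification, in which the acylpyridinium formed from the O-acylisourea acylates the hydrogen-bonded phenol of the salicylaldehyde under near-neutral conditions; any coumarin already formed by the pyridine base is simply carried into step 7.

Step 7
Reactants: 10 2-formyl-5-methoxyphenyl 2-[2-methoxy-4-(3-methylbut-2-en-1-yl)-5-(triisopropylsilyloxy)phenyl]acetate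
Product: 12 the silyl-protected 3-arylcoumarin 7-methoxy-3-[2-methoxy-4-(3-methylbut-2-en-1-yl)-5-(triisopropylsilyloxy)phenyl]-2H-chromen-2-one, via aldol lactone 11 (not isolated)
Conditions: 1,8-diazabicyclo[5.4.0]undec-7-ene (DBU, 0.5 equiv), 4 Å molecular sieves, CH2Cl2, 0 °C to rt
Reagents that add atoms: none
Why: DBU deprotonates the ester CH2, the only acidic carbon (it lies between an aryl ring and an aryl ester carbonyl, and the aldehyde has no α-hydrogen), and the enolate adds to the ortho formyl group in a 6-(enolexo)-exo-trig aldol closure that forms the C3–C4 bond and ring B as the 4-hydroxy-3,4-dihydrocoumarin 11. E1cB loss of water from 11 is irreversible because it creates the conjugated 2-pyranone, so it drains the reversible steps before it, including any reversible ketene/phenoxide dissociation of the ester enolate. The closest known reaction is the ring-closing half of the Perkin–Oglialoro coumarin synthesis, an intramolecular Knoevenagel condensation well established for O-(arylacetyl)salicylaldehydes. The two sp3 centres of 11 disappear on dehydration, so no stereocontrol is needed. The step needs chemoselectivity only: the sieves take up the released water so that neither the aryl ester nor the silyl ether is hydrolysed, and the prenyl olefin is inert to an amidine base.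

Step 8
Reactants: 12 7-methoxy-3-[2-methoxy-4-(3-methylbut-2-en-1-yl)-5-(triisopropylsilyloxy)phenyl]-2H-chromen-2-one
Product: 13 3-[5-hydroxy-2-methoxy-4-(3-methylbut-2-en-1-yl)phenyl]-7-methoxy-2H-chromen-2-one
Conditions: Bu4NF (1.1 equiv), AcOH (1.2 equiv), THF, 0 °C
Reagents that add atoms: none
Why: Fluoride-mediated desilylation of the aryl silyl ether, buffered with acetic acid so that the coumarin lactone is not opened and the ortho-prenylphenol is not cyclised.

Step 9
Reactants: 13 3-[5-hydroxy-2-methoxy-4-(3-methylbut-2-en-1-yl)phenyl]-7-methoxy-2H-chromen-2-one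
Product: 14 (6R)-6-hydroxy-4-methoxy-3-(7-methoxy-2-oxo-2H-chromen-3-yl)-6-(3-methylbut-2-en-1-yl)cyclohexa-2,4-dien-1-one
Conditions: (R)-2,2'-diiodyl-1,1'-binaphthyl (1.1 equiv, made beforehand from (R)-2,2'-diiodo-1,1'-binaphthyl and dimethyldioxirane), CH2Cl2, −40 to 0 °C; filtration, cold aq. NaHCO3 wash; solution of crude 14 used at once
Reagents that add atoms: (R)-2,2'-diiodyl-1,1'-binaphthyl, O=I(=O)c1ccc2ccccc2c1-c1c(I(=O)=O)ccc2ccccc12
Why: Hydroxylative phenol dearomatization with a pentavalent iodine reagent, in which the phenol binds to the iodyl centre and oxygen passes intramolecularly from iodine to the alkylated ortho carbon C4' (the other ortho carbon is shielded by the coumarinyl group and para attack is excluded by the cyclic transfer) to give the 6-alkyl-6-hydroxycyclohexa-2,4-dienone; the C4' configuration is set by reagent control through the binaphthyl axis, and the preformed reagent keeps peracid away from the prenyl olefin.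

Step 10
Reactants: 14 (6R)-6-hydroxy-4-methoxy-3-(7-methoxy-2-oxo-2H-chromen-3-yl)-6-(3-methylbut-2-en-1-yl)cyclohexa-2,4-dien-1-one
Product: 15 3-[(4R)-4-hydroxy-4-(3-methylbut-2-en-1-yl)-3,6-dioxocyclohex-1-en-1-yl]-7-methoxy-2H-chromen-2-one (CNP0250763.1)
Conditions: 5% aq. oxalic acid, THF, 0 °C to rt
Reagents that add atoms: water, O
Why: Acid-catalysed enol ether hydrolysis, in which protonation at C5' gives the oxocarbenium ion at C6', water adds and methanol leaves to give the C6' ketone and the C5' methylene; the quaternary C4' carbinol cannot epimerise, and the cold, weakly acidic, chloride-free medium should avoid dehydration to the quinone and cyclisation of the prenyl group.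

**Compound list**

1 | homogentisic acid lactone (5-hydroxybenzofuran-2(3H)-one) | O=C1Cc2cc(O)ccc2O1 | starting material
2 | 6-bromo-5-hydroxybenzofuran-2(3H)-one | O=C1Cc2cc(O)c(Br)cc2O1 | intermediate
3 | 6-bromo-5-(triisopropylsilyloxy)benzofuran-2(3H)-one | O=C1Cc2cc(O[Si](C(C)C)(C(C)C)C(C)C)c(Br)cc2O1 | intermediate
4 | methyl 2-[4-bromo-2-hydroxy-5-(triisopropylsilyloxy)phenyl]acetate (not isolated) | COC(=O)Cc1cc(O[Si](C(C)C)(C(C)C)C(C)C)c(Br)cc1O | intermediate
5 | methyl 2-[4-bromo-2-methoxy-5-(triisopropylsilyloxy)phenyl]acetate | COC(=O)Cc1cc(O[Si](C(C)C)(C(C)C)C(C)C)c(Br)cc1OC | intermediate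
6 | tributyl(3-methylbut-2-en-1-yl)stannane | CCCC[Sn](CCCC)(CCCC)CC=C(C)C | starting material
7 | methyl 2-[2-methoxy-4-(3-methylbut-2-en-1-yl)-5-(triisopropylsilyloxy)phenyl]acetate | COC(=O)Cc1cc(O[Si](C(C)C)(C(C)C)C(C)C)c(CC=C(C)C)cc1OC | intermediate
8 | 2-[2-methoxy-4-(3-methylbut-2-en-1-yl)-5-(triisopropylsilyloxy)phenyl]acetic acid | OC(=O)Cc1cc(O[Si](C(C)C)(C(C)C)C(C)C)c(CC=C(C)C)cc1OC | intermediate
9 | 2-hydroxy-4-methoxybenzaldehyde | COc1ccc(C=O)c(O)c1 | starting material
10 | 2-formyl-5-methoxyphenyl 2-[2-methoxy-4-(3-methylbut-2-en-1-yl)-5-(triisopropylsilyloxy)phenyl]acetate | COc1ccc(C=O)c(OC(=O)Cc2cc(O[Si](C(C)C)(C(C)C)C(C)C)c(CC=C(C)C)cc2OC)c1 | intermediate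
11 | 4-hydroxy-7-methoxy-3-[2-methoxy-4-(3-methylbut-2-en-1-yl)-5-(triisopropylsilyloxy)phenyl]chroman-2-one, mixture of diastereomers (not isolated) | COc1ccc2c(c1)OC(=O)C(c1cc(O[Si](C(C)C)(C(C)C)C(C)C)c(CC=C(C)C)cc1OC)C2O | intermediate
12 | 7-methoxy-3-[2-methoxy-4-(3-methylbut-2-en-1-yl)-5-(triisopropylsilyloxy)phenyl]-2H-chromen-2-one | COc1ccc2cc(-c3cc(O[Si](C(C)C)(C(C)C)C(C)C)c(CC=C(C)C)cc3OC)c(=O)oc2c1 | intermediate
13 | 3-[5-hydroxy-2-methoxy-4-(3-methylbut-2-en-1-yl)phenyl]-7-methoxy-2H-chromen-2-one | COc1ccc2cc(-c3cc(O)c(CC=C(C)C)cc3OC)c(=O)oc2c1 | intermediate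
14 | (6R)-6-hydroxy-4-methoxy-3-(7-methoxy-2-oxo-2H-chromen-3-yl)-6-(3-methylbut-2-en-1-yl)cyclohexa-2,4-dien-1-one | COc1ccc2cc(C3=CC(=O)[C@@](O)(CC=C(C)C)C=C3OC)c(=O)oc2c1 | intermediate
15 | 3-[(4R)-4-hydroxy-4-(3-methylbut-2-en-1-yl)-3,6-dioxocyclohex-1-en-1-yl]-7-methoxy-2H-chromen-2-one | COc1ccc2cc(C3=CC(=O)[C@@](O)(CC=C(C)C)CC3=O)c(=O)oc2c1 | target

**Step count and risks**

Total step count: 10. Longest linear sequence: 10 steps (1 to 15); stannane 6 and aldehyde 9 enter as purchased materials.

Steps most likely to fail:

1. Step 9. Oxygen may be transferred to the unsubstituted ortho carbon C2' and the ring oxidised on to an ortho-quinone. The para-methoxy position may be oxidised to the para-quinone. The binaphthyl axis may discriminate poorly between the two faces of this biaryl phenol. The ortho-quinol may dimerise by [4+2] cycloaddition before it is hydrolysed. The fallback gives up reagent control and reaches the single enantiomer by resolution. It sets out from 13: stabilized 2-iodoxybenzoic acid (SIBX, the formulation of IBX with benzoic acid and isophthalic acid) in THF at rt should give the racemic ortho-quinol F1. Hydrolysis with aqueous oxalic acid as in step 10 should give the racemic enedione F2. Preparative HPLC on a chiral stationary phase then separates the (R)-enantiomer from the (S)-enantiomer F3, and the route is rejoined at 15.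

2. Step 4. Oxidative addition may be slow at the electron-rich bromide flanked by the silyloxy group. Allyl transposition on palladium may give the 1,1-dimethylallyl isomer. Protodestannylation or olefin migration may compete at 95 °C. The fallback builds the prenyl group in two stages and sets out from 5. Stille coupling with allyltributylstannane (Pd(PPh3)4, toluene, 100 °C), whose symmetrical allyl group cannot transpose, should give methyl 2-[4-allyl-2-methoxy-5-(triisopropylsilyloxy)phenyl]acetate F4. Olefin cross-metathesis of F4 with excess 2-methyl-2-butene (second-generation Grubbs catalyst (H2IMes)(PCy3)Cl2Ru=CHPh, CH2Cl2, 40 °C) then comes back to the route at 7.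

3. Step 7. The ester enolate may fragment by E1cB into an arylketene and the salicylaldehyde phenoxide, and capture of the ketene by traces of water would amount to ester cleavage. DBU may attack the acyl carbon. Hydroxide from the released water may remove the silyl group. The fallback replaces the preformed ester by a one-pot Perkin–Oglialoro condensation. It sets out from 8 together with aldehyde 9: Ac2O and Et3N at 110 °C form the mixed anhydride of 8, whose CH2 is more acidic, and condensation with 9 and lactonisation come back to the route at 12. No new compound is made on this way (F0).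

**Further compounds**

F1 | step 9 | racemic 6-hydroxy-4-methoxy-3-(7-methoxy-2-oxo-2H-chromen-3-yl)-6-(3-methylbut-2-en-1-yl)cyclohexa-2,4-dien-1-one | COc1ccc2cc(C3=CC(=O)C(O)(CC=C(C)C)C=C3OC)c(=O)oc2c1
F2 | step 9 | racemic 3-[4-hydroxy-4-(3-methylbut-2-en-1-yl)-3,6-dioxocyclohex-1-en-1-yl]-7-methoxy-2H-chromen-2-one | COc1ccc2cc(C3=CC(=O)C(O)(CC=C(C)C)CC3=O)c(=O)oc2c1
F3 | step 9 | 3-[(4S)-4-hydroxy-4-(3-methylbut-2-en-1-yl)-3,6-dioxocyclohex-1-en-1-yl]-7-methoxy-2H-chromen-2-one | COc1ccc2cc(C3=CC(=O)[C@](O)(CC=C(C)C)CC3=O)c(=O)oc2c1
F4 | step 4 | methyl 2-[4-allyl-2-methoxy-5-(triisopropylsilyloxy)phenyl]acetate | COC(=O)Cc1cc(O[Si](C(C)C)(C(C)C)C(C)C)c(CC=C)cc1OC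
F0 | step 7 | none | none
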